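**Retrosynthetic overview**
1. Target ⇐ C13–C14 Stille vinylation of a terminal enol triflate ⇐ bicyclic methyl ketone that already carries 6-OAc, 8-OH and 18-OH.
2. Bicyclic ketone ⇐ one cationic cascade of an acyclic (S)-2,2-disubstituted epoxide / (R)-allylic acetate / methyl ketone: the oxirane opens at C4, ring A closes (C4–C5), then ring B (C10–C9), and the ketone oxygen captures C8 (transient pyran ring C, opened in the work-up).
3. Acyclic precursor ⇐ C6–C7 by enantioselective propargylation of an enal; C8=C9 and C9–C11 by methylalumination of the alkyne and 1,4-addition to methyl vinyl ketone.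
4. Enal diol ⇐ geranyl acetate by allylic oxidation, Sharpless epoxidation and hydride opening at the secondary oxirane carbon (sets the tertiary carbinol that becomes the oxirane).
5. Stereocontrol: C4 from the oxirane (inversion); C5, C8, C9 and C10 from the single C6 acetate through allylic 1,3-strain in the chair–chair fold.

Assumption: the SMILES is read as ent-6α-acetoxylabda-13(16),14-diene-8α,18-diol (6-O-acetylandalusol), 4S,5S,6R,8S,9S,10R; labdane numbering (C1–C20, C18 = equatorial CH2O on C4) is used for all cyclic compounds and for the matching carbons of the acyclic precursors.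

**Route**

Step 1
Reactants: 1 geranyl acetate
Product: 2 (2E,6E)-8-hydroxy-3,7-dimethylocta-2,6-dien-1-yl acetate
Conditions: SeO2 (cat.), t-BuOOH, salicylic acid (cat.), CH2Cl2, rt
Reagents that add atoms: tert-butyl hydroperoxide, CC(C)(C)OO (terminal oxidant; the oxygen reaches carbon by way of selenium dioxide, O=[Se]=O)
Why: Catalytic SeO2 allylic oxidation (ene reaction then [2,3]-sigmatropic shift) attacks only the E-methyl of the electron-rich terminal alkene, the 2,3-alkene being deactivated by its allylic acetate; no stereocentre is formed and the E geometry is kept.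

Step 2
Reactants: 2 (2E,6E)-8-hydroxy-3,7-dimethylocta-2,6-dien-1-yl acetate
Product: 3 (2E)-5-[(2R,3R)-3-(hydroxymethyl)-3-methyloxiran-2-yl]-3-methylpent-2-en-1-yl acetate
Conditions: Ti(OiPr)4 (10 mol%), D-(−)-diethyl tartrate (12 mol%), t-BuOOH, 4 Å molecular sieves (zeolite Na12Al12Si12O48), CH2Cl2, −20 °C
Reagents that add atoms: tert-butyl hydroperoxide, CC(C)(C)OO
Why: Sharpless asymmetric epoxidation touches only the free allylic alcohol, and the D-(−)-tartrate catalyst delivers oxygen to the face that gives the (2R,3R)-oxirane (the mirror of the 2S,3S sense given by the L-(+)-ester), which fixes the future C4 carbinol by reagent control.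

Step 3
Reactants: 3 (2E)-5-[(2R,3R)-3-(hydroxymethyl)-3-methyloxiran-2-yl]-3-methylpent-2-en-1-yl acetate
Product: 4 (2E,7S)-3,7-dimethyloct-2-ene-1,7,8-triol
Conditions: i-Bu2AlH (6 equiv), CH2Cl2, −78 → 0 °C; aq. potassium sodium tartrate (KNaC4H4O6)
Reagents that add atoms: none
Why: Regioselective hydride opening of a 2,3-epoxy alcohol: i-Bu2AlH delivers hydride by SN2 to the secondary oxirane carbon and not to the quaternary one, so the quaternary C–O bond survives as the (7S) tertiary alcohol of a 1,2-diol, and the same reagent reductively removes the acetate.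

Step 4
Reactants: 4 (2E,7S)-3,7-dimethyloct-2-ene-1,7,8-triol
Product: 5 (2E,7S)-7,8-dihydroxy-3,7-dimethyloct-2-enal
Conditions: MnO2 (15 equiv), CH2Cl2, rt
Reagents that add atoms: none
Why: MnO2 allylic oxidation converts only the allylic primary alcohol into the enal and leaves the saturated 1,2-diol, the E alkene and the stereocentre untouched.

Step 5
Reactants: 5 (2E,7S)-7,8-dihydroxy-3,7-dimethyloct-2-enal; 6 allenylboronic acid pinacol ester
Product: 7 (4R,5E,10S)-6,10-dimethylundec-5-en-1-yne-4,10,11-triol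
Conditions: (R)-TRIP [(R)-3,3′-bis(2,4,6-triisopropylphenyl)-1,1′-binaphthyl-2,2′-diyl hydrogen phosphate] (5 mol%), 4 Å molecular sieves, toluene, −20 °C
Reagents that add atoms: allenylboronic acid pinacol ester (6), C=C=CB1OC(C)(C)C(C)(C)O1
Why: Chiral phosphoric acid-catalysed propargylboration: the allenylboronate adds through a closed six-membered SE2′ transition state held by the catalyst, giving only the homopropargylic alcohol and setting the carbinol (future C6) as R; (R)-TRIP is expected to give this sense by analogy with its aldehyde allyl- and propargylborations, and the antipodal acid is used should the sense prove opposite.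

Step 6
Reactants: 7 (4R,5E,10S)-6,10-dimethylundec-5-en-1-yne-4,10,11-triol; 8 trimethylaluminium; 9 methyl vinyl ketone
Product: 11 (5E,8R,9E,14S)-8,14,15-trihydroxy-6,10,14-trimethylpentadeca-5,9-dien-2-one, via alkenylalane 10 (not isolated)
Conditions: AlMe3 (6 equiv), Cp2ZrCl2 (0.3 equiv), CH2Cl2, 0 °C → rt; then THF, CuBr·SMe2 (10 mol%), methyl vinyl ketone (3 equiv), −20 °C; aq. potassium sodium tartrate
Reagents that add atoms: trimethylaluminium (8), C[Al](C)C; methyl vinyl ketone (9), C=CC(C)=O
Why: Negishi zirconium-catalysed carboalumination adds CH3 and Al syn across the alkyne with Al on the terminal carbon, giving the E-trisubstituted alkenylalane, and its copper-catalysed conjugate addition to methyl vinyl ketone installs the 4-oxopentyl end in the same flask; the hydroxyls ride as aluminium alkoxides and no stereocentre is touched.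

Step 7
Reactants: 11 (5E,8R,9E,14S)-8,14,15-trihydroxy-6,10,14-trimethylpentadeca-5,9-dien-2-one
Product: 13 (5E,8R,9E)-8-hydroxy-6,10-dimethyl-13-[(2S)-2-methyloxiran-2-yl]trideca-5,9-dien-2-one, via primary tosylate 12 (not isolated)
Conditions: TsCl (1.05 equiv), Et3N, Bu2SnO (5 mol%), CH2Cl2, 0 °C; then K2CO3, MeOH, rt
Reagents that add atoms: none
Why: Stannylene-acetal-mediated sulfonylation activates only the primary hydroxyl of the 1,2-diol, and intramolecular Williamson displacement by the tertiary alkoxide closes the oxirane without breaking the quaternary C–O bond, so the S configuration is retained.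

Step 8
Reactants: 13 (5E,8R,9E)-8-hydroxy-6,10-dimethyl-13-[(2S)-2-methyloxiran-2-yl]trideca-5,9-dien-2-one; 14 acetic anhydride
Product: 15 (5E,8R,9E)-6,10-dimethyl-13-[(2S)-2-methyloxiran-2-yl]-2-oxotrideca-5,9-dien-8-yl acetate
Conditions: Ac2O, pyridine, DMAP (cat.), CH2Cl2, 0 °C → rt
Reagents that add atoms: acetic anhydride (14), CC(=O)OC(C)=O
Why: DMAP-catalysed acylation of the only remaining hydroxyl puts the acetate of the target on the future C6 before ring formation, without touching the stereocentre, the oxirane or the ketone.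

Step 9
Reactants: 15 (5E,8R,9E)-6,10-dimethyl-13-[(2S)-2-methyloxiran-2-yl]-2-oxotrideca-5,9-dien-8-yl acetate
Product: 17 ent-6α-acetoxy-8α,18-dihydroxy-14,15-dinorlabdan-13-one, via tricyclic enol ether 16 (not isolated)
Conditions: MeAlCl2 (3 equiv), CH2Cl2, −78 °C; then 1 M HCl, THF, 0 °C
Reagents that add atoms: water, O
Why: Lewis acid-promoted epoxide-initiated cation–olefin bicyclization terminated by the ketone oxygen, the chemical counterpart of the labdane-forming cyclase step: C5 attacks C4 anti to the oxirane oxygen (inversion, CH2O equatorial, CH3 axial); allylic 1,3-strain between the C6 acetoxy group and the cis methyl on C10 allows only the chair–chair fold that places the acetate equatorial; the two E alkenes give the trans ring fusion and the equatorial C9 chain; the carbonyl oxygen adds to C8 anti to the new C9–C10 bond (equatorial O, axial CH3), so C4, C5, C10, C9 and C8 are set together; aqueous acid then opens the cyclic enol ether to the hydroxy ketone.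

Step 10
Reactants: 17 ent-6α-acetoxy-8α,18-dihydroxy-14,15-dinorlabdan-13-one
Product: 21 ent-6α-acetoxy-8α,18-dihydroxy-14,15-dinorlabd-13(16)-en-13-yl trifluoromethanesulfonate, via bis(trimethylsilyl) ether 18 (not isolated), via potassium enolate 19 (not isolated), via silylated enol triflate 20 (not isolated)
Conditions: (Me3Si)2NH, Me3SiCl (cat.), CH2Cl2, rt, evaporate; KN(SiMe3)2 (1.2 equiv), THF, −78 °C, then Comins' reagent; AcOH, THF/H2O, rt
Reagents that add atoms: Comins' reagent [N-(5-chloropyridin-2-yl)bis(trifluoromethanesulfonimide)], FC(F)(F)S(=O)(=O)N(c1ccc(Cl)cn1)S(=O)(=O)C(F)(F)F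
Why: Transient O-silylation removes both hydroxyl protons and with them the risk of alkoxide-driven 6→18 acetyl migration, after which kinetic enolization of the methyl ketone on its CH3 side by the bulky amide and O-sulfonylation by Comins' reagent give the terminal enol triflate (kinetic enolate trapping); mild acid then frees the alcohols and no stereocentre is involved.

Step 11
Reactants: 21 ent-6α-acetoxy-8α,18-dihydroxy-14,15-dinorlabd-13(16)-en-13-yl trifluoromethanesulfonate; 22 tributyl(vinyl)stannane
Product: 23 ent-6α-acetoxylabda-13(16),14-diene-8α,18-diol (6-O-acetylandalusol, CNP0312185.1)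
Conditions: Pd(PPh3)4 (5 mol%), LiCl (3 equiv), THF, 65 °C
Reagents that add atoms: tributyl(vinyl)stannane (22), C=C[Sn](CCCC)(CCCC)CCCC
Why: Stille coupling of the enol triflate (oxidative addition to zerovalent palladium, chloride-assisted transmetalation, reductive elimination) forms the C13–C14 bond and so the 2-substituted 1,3-diene under neutral conditions that tolerate the free alcohols and the acetate; no stereocentre is touched.

**Compound list**
1 | geranyl acetate, (2E)-3,7-dimethylocta-2,6-dien-1-yl acetate | CC(C)=CCC/C(C)=C/COC(C)=O | starting material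
2 | (2E,6E)-8-hydroxy-3,7-dimethylocta-2,6-dien-1-yl acetate | OC/C(C)=C/CC/C(C)=C/COC(C)=O | intermediate
3 | (2E)-5-[(2R,3R)-3-(hydroxymethyl)-3-methyloxiran-2-yl]-3-methylpent-2-en-1-yl acetate | OC[C@@]1(C)O[C@@H]1CC/C(C)=C/COC(C)=O | intermediate
4 | (2E,7S)-3,7-dimethyloct-2-ene-1,7,8-triol | OC[C@@](C)(O)CCC/C(C)=C/CO | intermediate
5 | (2E,7S)-7,8-dihydroxy-3,7-dimethyloct-2-enal | OC[C@@](C)(O)CCC/C(C)=C/C=O | intermediate
6 | allenylboronic acid pinacol ester, 4,4,5,5-tetramethyl-2-(propa-1,2-dien-1-yl)-1,3,2-dioxaborolane | C=C=CB1OC(C)(C)C(C)(C)O1 | starting material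
7 | (4R,5E,10S)-6,10-dimethylundec-5-en-1-yne-4,10,11-triol | OC[C@@](C)(O)CCC/C(C)=C/[C@H](O)CC#C | intermediate
8 | trimethylaluminium | C[Al](C)C | starting material
9 | methyl vinyl ketone, but-3-en-2-one | C=CC(C)=O | starting material
10 | (1E,4R,5E,10S)-alkenyldimethylalane from syn-methylalumination of 7, the three hydroxyls as dimethylaluminium alkoxides; formed in the flask | C[Al](C)OC[C@@](C)(O[Al](C)C)CCC/C(C)=C/[C@H](O[Al](C)C)C/C(C)=C/[Al](C)C | intermediate
11 | (5E,8R,9E,14S)-8,14,15-trihydroxy-6,10,14-trimethylpentadeca-5,9-dien-2-one | OC[C@@](C)(O)CCC/C(C)=C/[C@H](O)C/C(C)=C/CCC(C)=O | intermediate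
12 | (2S,6E,8R,10E)-2,8-dihydroxy-2,6,10-trimethyl-14-oxopentadeca-6,10-dien-1-yl 4-methylbenzenesulfonate; formed in the flask | Cc1ccc(cc1)S(=O)(=O)OC[C@@](C)(O)CCC/C(C)=C/[C@H](O)C/C(C)=C/CCC(C)=O | intermediate
13 | (5E,8R,9E)-8-hydroxy-6,10-dimethyl-13-[(2S)-2-methyloxiran-2-yl]trideca-5,9-dien-2-one | C[C@@]1(CO1)CCC/C(C)=C/[C@H](O)C/C(C)=C/CCC(C)=O | intermediate
14 | acetic anhydride | CC(=O)OC(C)=O | starting material
15 | (5E,8R,9E)-6,10-dimethyl-13-[(2S)-2-methyloxiran-2-yl]-2-oxotrideca-5,9-dien-8-yl acetate | C[C@@]1(CO1)CCC/C(C)=C/[C@H](OC(C)=O)C/C(C)=C/CCC(C)=O | intermediate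
16 | ent-6α-acetoxy-8α,13-epoxy-14,15-dinorlabd-12-en-18-ol (4S,5S,6R,8S,9S,10R; trans-decalin fused to a 6-methyl-3,4-dihydro-2H-pyran through C8–O); formed in the flask | CC1=CC[C@H]2[C@]3(C)CCC[C@](C)(CO)[C@H]3[C@H](OC(C)=O)C[C@]2(C)O1 | intermediate
17 | ent-6α-acetoxy-8α,18-dihydroxy-14,15-dinorlabdan-13-one (4S,5S,6R,8S,9S,10R; trans-decalin, axial CH3 on C4, C8 and C10, equatorial CH2OH on C4, OAc on C6, OH on C8 and 3-oxobutyl on C9) | CC(=O)CC[C@H]1[C@]2(C)CCC[C@](C)(CO)[C@H]2[C@H](OC(C)=O)C[C@]1(C)O | intermediate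
18 | 8,18-bis(trimethylsilyl) ether of 17; formed in the flask | CC(=O)CC[C@H]1[C@]2(C)CCC[C@](C)(CO[Si](C)(C)C)[C@H]2[C@H](OC(C)=O)C[C@]1(C)O[Si](C)(C)C | intermediate
19 | potassium C13(16)-enolate of 18; formed in the flask | C=C([O-])CC[C@H]1[C@]2(C)CCC[C@](C)(CO[Si](C)(C)C)[C@H]2[C@H](OC(C)=O)C[C@]1(C)O[Si](C)(C)C.[K+] | intermediate
20 | 8,18-bis(trimethylsilyl) ether of 21; formed in the flask | C=C(OS(=O)(=O)C(F)(F)F)CC[C@H]1[C@]2(C)CCC[C@](C)(CO[Si](C)(C)C)[C@H]2[C@H](OC(C)=O)C[C@]1(C)O[Si](C)(C)C | intermediate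
21 | ent-6α-acetoxy-8α,18-dihydroxy-14,15-dinorlabd-13(16)-en-13-yl trifluoromethanesulfonate (4S,5S,6R,8S,9S,10R) | C=C(OS(=O)(=O)C(F)(F)F)CC[C@H]1[C@]2(C)CCC[C@](C)(CO)[C@H]2[C@H](OC(C)=O)C[C@]1(C)O | intermediate
22 | tributyl(vinyl)stannane | C=C[Sn](CCCC)(CCCC)CCCC | starting material
23 | ent-6α-acetoxylabda-13(16),14-diene-8α,18-diol, 6-O-acetylandalusol (4S,5S,6R,8S,9S,10R) | C=CC(=C)CC[C@H]1[C@]2(C)CCC[C@](C)(CO)[C@H]2[C@H](OC(C)=O)C[C@]1(C)O | target

**Totals**
Total step count: 11. Longest linear sequence: 11 steps (1 → 23).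

**Steps most likely to fail**

Step 9 (bicyclization). The allylic acetate lowers the nucleophilicity of the C5=C10 alkene and may ionise under MeAlCl2. The 2,2-disubstituted oxirane may then rearrange by 1,2-hydride shift to an aldehyde, or open to a chlorohydrin, before ring A closes. An SN1-like opening would also erode C4. The fallback sets out from 13 and comes back at 17, and it moves the acetate to after ring formation. The free alcohol 13 is cyclised itself (MeAlCl2, CH2Cl2, −78 °C), its hydroxyl being present as an aluminium alkoxide that withdraws far less and does not ionise readily. This gives the tricyclic enol ether ent-8α,13-epoxy-14,15-dinorlabd-12-ene-6α,18-diol F1, which the acidic work-up opens to ent-6α,8α,18-trihydroxy-14,15-dinorlabdan-13-one F2. Acetylation of both non-tertiary hydroxyls (Ac2O, pyridine, DMAP) gives ent-6α,18-diacetoxy-8α-hydroxy-14,15-dinorlabdan-13-one F3. Selective methanolysis of the unhindered primary 18-acetate (K2CO3, MeOH, 0 °C, or a lipase) returns 17.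

Step 6 (methylalumination and 1,4-addition on the unprotected triol). Three equivalents of AlMe3 are used up by the hydroxyls, excess AlMe3 can transfer CH3 to the enone, and methyl vinyl ketone polymerises easily. The fallback sets out from 7 and comes back at 11, replacing the conjugate addition by a cross-coupling. The alkenylalane 10 is quenched with I2 to (1E,4R,5E,10S)-1-iodo-2,6,10-trimethylundeca-1,5-diene-4,10,11-triol F4. Commercial 2-methyl-2-vinyl-1,3-dioxolane is hydroborated with 9-BBN to 9-[2-(2-methyl-1,3-dioxolan-2-yl)ethyl]-9-borabicyclo[3.3.1]nonane F5. B-alkyl Suzuki–Miyaura coupling of F5 with F4 (PdCl2(dppf), K3PO4, DMF/H2O) gives (2S,6E,8R,10E)-2,6,10-trimethyl-13-(2-methyl-1,3-dioxolan-2-yl)trideca-6,10-diene-1,2,8-triol F6. Pyridinium p-toluenesulfonate in wet acetone removes the dioxolane and gives 11.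

Step 10 (kinetic enol triflate). The amide base may enolise toward C12 or touch the acetate, and partial loss of the silyl groups would expose an alkoxide next to the acetate. The fallback sets out from 17 and comes back at 23, avoiding enolate chemistry altogether. Ketone 17 is condensed with 1,2-bis(tert-butyldimethylsilyl)hydrazine (Sc(OTf)3 cat.) to its N-tert-butyldimethylsilyl hydrazone F7. I2 and tetramethylguanidine (Barton vinyl iodide synthesis, which gives the 2-iodo-1-alkene from methyl ketones) convert F7 into ent-6α-acetoxy-13-iodo-14,15-dinorlabd-13(16)-ene-8α,18-diol F8. Stille coupling of F8 with 22 (Pd(PPh3)4, THF, 65 °C) gives 23.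

**Further compounds**
F1 | step 9 | ent-8α,13-epoxy-14,15-dinorlabd-12-ene-6α,18-diol | CC1=CC[C@H]2[C@]3(C)CCC[C@](C)(CO)[C@H]3[C@H](O)C[C@]2(C)O1
F2 | step 9 | ent-6α,8α,18-trihydroxy-14,15-dinorlabdan-13-one | CC(=O)CC[C@H]1[C@]2(C)CCC[C@](C)(CO)[C@H]2[C@H](O)C[C@]1(C)O
F3 | step 9 | ent-6α,18-diacetoxy-8α-hydroxy-14,15-dinorlabdan-13-one | CC(=O)CC[C@H]1[C@]2(C)CCC[C@](C)(COC(C)=O)[C@H]2[C@H](OC(C)=O)C[C@]1(C)O
F4 | step 6 | (1E,4R,5E,10S)-1-iodo-2,6,10-trimethylundeca-1,5-diene-4,10,11-triol | OC[C@@](C)(O)CCC/C(C)=C/[C@H](O)C/C(C)=C/I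
F5 | step 6 | 9-[2-(2-methyl-1,3-dioxolan-2-yl)ethyl]-9-borabicyclo[3.3.1]nonane | CC1(CCB2C3CCCC2CCC3)OCCO1
F6 | step 6 | (2S,6E,8R,10E)-2,6,10-trimethyl-13-(2-methyl-1,3-dioxolan-2-yl)trideca-6,10-diene-1,2,8-triol | OC[C@@](C)(O)CCC/C(C)=C/[C@H](O)C/C(C)=C/CCC1(C)OCCO1
F7 | step 10 | N-tert-butyldimethylsilyl hydrazone of 17 (C=N geometry not defined) | CC(=NN[Si](C)(C)C(C)(C)C)CC[C@H]1[C@]2(C)CCC[C@](C)(CO)[C@H]2[C@H](OC(C)=O)C[C@]1(C)O
F8 | step 10 | ent-6α-acetoxy-13-iodo-14,15-dinorlabd-13(16)-ene-8α,18-diol | C=C(I)CC[C@H]1[C@]2(C)CCC[C@](C)(CO)[C@H]2[C@H](OC(C)=O)C[C@]1(C)O
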